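The runs come from a simulation with constants of no real substance; noise was put on by code.

The starting material left over in cedar after 2.00 min was 87.5% of the charge, against 86.5% in ash after 4.00 min, although cedar had half of the second substrate of ash; cedar also had twice the enzyme for half the time, so I treated the two runs as equal in enzyme times time.

in all of them: starting material 0.10 M
- ash: second substrate 0.10 M; enzyme 5 µM; run made earlier
- maple: second substrate 0.10 M; enzyme 7.5 µM; run made earlier
- cedar: second substrate 0.050 M; enzyme 10 µM; run made earlier
- flask: second substrate 0.100 M; enzyme 10 µM

| run | time / min | target / % | starting material / % |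
|---|---|---|---|
| ash | 0.250 | 1.8 | 99.3 |
| ash | 0.500 | 2.6 | 98.9 |
| ash | 0.833 | 3.0 | 97.0 |
| ash | 1.33 | 5.3 | 94.8 |
| ash | 2.00 | 6.0 | 93.5 |
| ash | 4.00 | 12.9 | 86.5 |
| maple | 0.250 | 1.0 | 100.2 |
| maple | 0.500 | 3.2 | 95.3 |
| maple | 0.833 | 4.8 | 95.1 |
| maple | 1.33 | 7.5 | 93.9 |
| maple | 2.00 | 11.6 | 89.4 |
| maple | 4.00 | 18.3 | 83.4 |
| cedar | 0.250 | 0.5 | 98.1 |
| cedar | 0.500 | 2.0 | 96.0 |
| cedar | 1.00 | 6.4 | 93.2 |
| cedar | 2.00 | 11.3 | 87.5 |
| cedar | 4.00 | 17.5 | 81.9 |

(standard deviation of a reading: 1 percentage point)

- what may be going on: starting material + enzyme <-> starting complex; second substrate + starting complex <-> ternary complex; ternary complex -> enzyme + target; second substrate + enzyme -> spent catalyst; second substrate -> decomposed reagent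

1. apparent order in second substrate when 10% of the starting material are converted (percent change of the rate of making target for one percent more second substrate charged)

From the target in that pair, 11.3% against 12.9% of the charge, I took the logarithm of the target ratio over the logarithm of the charge ratio and got 0.191. This charge exponent, an apparent order, is the percent gain in target for one percent more second substrate at equal enzyme times time, so zero means that the charge does not matter and one means that target follows it. The flask has twice the second substrate of cedar with the same enzyme, so I expected it to run 1.14 times as fast as cedar near the conversion asked about. To test whether one number was enough I took the earlier pair, cedar at 1.00 min and ash at 2.00 min, which gave −0.0931; with a scatter of 1 percentage point on readings of 6.4% and 6.0% I could not tell the two exponents apart, so I kept 0.191 as a loose reading.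

The forecast was 0.3, higher than my exponent, with the caution “Noise and catalyst loss leave this loose.”

The flask gave 0.24 at that conversion, reached after 1.42 min.

    starting material + enzyme ⇌ starting complex (K = 8.60 M⁻¹, k = 7000 M⁻¹ s⁻¹)
    second substrate + starting complex ⇌ ternary complex (K = 190 M⁻¹, k = 46000 M⁻¹ s⁻¹)
    ternary complex → enzyme + target (k = 14.0 s⁻¹)
    second substrate + enzyme → spent catalyst (k = 0.00170 M⁻¹ s⁻¹)
    second substrate → decomposed reagent (k = 0.00610 s⁻¹)

My 0.191, read across the charges of cedar and ash, came out lower than the 0.24 of the flask, which is a local slope at its own charge. The way back from ternary complex to second substrate and starting complex is a part of the reason for that exponent, not the main one: the run of this flask without it has an exponent of 0.014 instead of 0.24.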